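The ratio of the substrate charges in the two earlier runs was 2.31, yet at 20.0 h the north-west run held 12.0% of its substrate and the south run 11.9%, a gap inside the scatter of 0.3 percentage points. So in these two runs, both with 2 mM of acid, the share reacted did not follow the charge. I treated the decay as pseudo-first-order and took from those two readings a decay constant k of 0.106 h⁻¹.

| setting | north-west | south | flask |
|---|---|---|---|
| substrate | 13 mM | 30 mM | 20 mM |
| acid | 2 mM | 2 mM | 2.00 mM |
| remark | run made earlier | run made earlier |  |
| time |  |  | 20 h |

- north-west (time / h: substrate / %, product / %): 1.33: 86.4, 13.1; 4.00: 65.2, 35.2; 8.00: 42.3, 57.7; 10.0: 34.3, 66.2; 15.0: 20.2, 80.4; 20.0: 12.0, 88.3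
- south (time / h: substrate / %, product / %): 3.00: 72.2, 27.9; 6.00: 52.5, 47.8; 10.0: 34.0, 66.3; 12.0: 27.0, 73.2; 15.0: 19.6, 80.4; 20.0: 11.9, 88.7

(readings scatter by 0.3 percentage points)

- part of the substrate that has reacted at 20 h
- pH of the solution at 20 h

- acid is the free proton; pH is minus the decimal logarithm of its molar concentration

That k gave 6.53 h as the crossing time, the moment at which substrate and product stand level, reckoned as the natural logarithm of 2 over k. My decision was whether the new flask, with 20 mM of substrate, needed a longer run. The two runs showed k at one acid charge, so I kept the acid at 2.00 mM. A reading at 20 h lay 3.06 crossing times out, and by my reckoning 88.1% would have reacted, so I left the time as it was.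

The forecast gave 88.1%, within 87.4% to 88.8%, and pH 2.7, within 2.64 to 2.76, holding that “the acid appears to act as a catalyst and is not consumed”.

The flask gave 88.3% and pH 2.70.

    substrate + acid → weak acid + acid + product (k = 41.8 M⁻¹ h⁻¹)
    crystals ⇌ weak acid, rate k2*(cs2 - [weak acid]) while solid is left; crystals form when [weak acid] > cs2 (solubility = 0.320 mM, k = 1.16 h⁻¹)
    substrate → weak acid + product (k = 0.0225 h⁻¹)
    weak acid ⇌ conjugate base + acid, settled at all times (K = 6.30 × 10⁻⁵ M)

At 20.0 h the flask held 17.1 mM of crystals and 0.557 mM of weak acid, but its conjugate base, at 0.0174 mM, was far less than the 2.00 mM of acid charged, and acid stood at 101% of its charge. The neighbour flask, with the same charges, was read at 5.0 h, earlier than my crossing time of 6.53 h. So I reckoned 41.1% reacted and substrate still ahead of product. That flask gave 41.7% reacted, with 58% of its substrate left.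

The numbers in the tables were computed with made-up constants; noise was put on by code.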